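**Retrosynthetic overview**
1. Kazinol K ⇐ global O-deprotection, after an aryl prenyl ether Claisen rearrangement has placed the 1,1-dimethylallyl group on ring A.
2. Propane bridge ⇐ B-alkyl Suzuki coupling of chromen-6-yl triflate 16 with the 9-BBN adduct of allylarene 21 (ring A bought as 4-bromoresorcinol).
3. Key step: arene ring B and the pyran ring form together in one thermal operation from the monocyclic 4-alkenyl-4-hydroxycyclobutenone 11 (4π opening, 6π closure, o-quinone methide, oxa-6π closure).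
4. 11 ⇐ methyl semisquarate 9 (from dimethyl squarate) + α-stannyl allylic alcohol 6 (from prenal, ethynylmagnesium bromide and prenyl bromide).
5. Ring order: ring A is purchased; ring B and then the pyran ring are formed in step 5; no other ring is made.

Assumption: Kazinol K has no stereocentre and no stereogenic alkene, so "single enantiomer" means the compound as drawn; intermediates with stereocentres are used as racemates or diastereomer mixtures.

**Step 1**
Reactants: 1 3-methylbut-2-enal (prenal); 2 ethynylmagnesium bromide; 3 1-bromo-3-methylbut-2-ene (prenyl bromide)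
Product: 5 2,9-dimethyldeca-2,8-dien-5-yn-4-ol, via bromomagnesium 5-methylhex-4-en-1-yn-3-olate 4 (not isolated)
Conditions: 2, THF, 0 °C; then EtMgBr (1.1 equiv), 40 °C; CuCl (10 mol%), 3, 50 °C; H2O work-up
Reagents that add atoms: none
Why: Grignard 1,2-addition to the enal, then Cu(I)-catalysed SN2 allylation of the alkynyl Grignard formed in situ (skipped-enyne synthesis); the racemic carbinol centre is destroyed in step 5.

**Step 2**
Reactants: 5 2,9-dimethyldeca-2,8-dien-5-yn-4-ol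
Product: 6 (5E)-2,9-dimethyl-5-(tributylstannyl)deca-2,5,8-trien-4-ol
Conditions: Bu3SnH, Mo(CO)3(CNt-Bu)3 (3 mol%), THF, 55 °C
Reagents that add atoms: tributyltin hydride CCCC[SnH](CCCC)CCCC
Why: Mo-catalysed syn-hydrostannation of a propargylic alcohol (Kazmaier type) puts tin on the carbinol-proximal carbon and H cis to tin, which fixes the 5E alkene.

**Step 3**
Reactants: 7 3,4-dimethoxycyclobut-3-ene-1,2-dione (dimethyl squarate)
Product: 9 3-methoxycyclobut-3-ene-1,2-dione (methyl semisquarate), via 4-hydroxy-2,3-dimethoxycyclobut-2-en-1-one 8 (not isolated)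
Conditions: LiAlH(Ot-Bu)3, THF, −78 → −20 °C; then 6 M HCl, CH2Cl2, rt
Reagents that add atoms: water O
Why: Liebeskind-type semisquarate synthesis (known for the isopropyl ester, used here by analogy): hydride 1,2-addition to one squarate carbonyl, then acid-induced allylic transposition through the methoxy-stabilised cation with loss of MeOH.

**Step 4**
Reactants: 6 (5E)-2,9-dimethyl-5-(tributylstannyl)deca-2,5,8-trien-4-ol; 9 methyl semisquarate
Product: 11 4-hydroxy-4-[(5E)-4-hydroxy-2,9-dimethyldeca-2,5,8-trien-5-yl]-3-methoxycyclobut-2-en-1-one, via dilithio vinyl alkoxide 10 (not isolated)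
Conditions: 6, n-BuLi (2.1 equiv), THF, −78 → −40 °C; then 9, −78 °C; AcOH (2.1 equiv), −78 °C
Reagents that add atoms: none
Why: Sn–Li exchange with retention of alkene geometry, then Liebeskind–Moore 1,2-addition to the more electrophilic carbonyl (the one next to C–OMe, not the vinylogous-ester carbonyl); both new stereocentres become sp2 in step 5, so the diastereomer mixture is used as such.

**Step 5 (key step)**
Reactants: 11 4-hydroxy-4-[(5E)-4-hydroxy-2,9-dimethyldeca-2,5,8-trien-5-yl]-3-methoxycyclobut-2-en-1-one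
Product: 15 8-methoxy-2,2-dimethyl-5-(3-methylbut-2-en-1-yl)-2H-chromen-6-ol, via dienylketene 12 (not isolated), via hydroquinone 13 (not isolated), via o-quinone methide 14 (not isolated)
Conditions: PhMe (degassed, 0.02 M), 110 °C, Ar
Reagents that add atoms: none
Why: Proposed new method: thermal 4π ring opening of the cyclobutenone (OH rotates outward, alkenyl inward) gives dienylketene 12, whose 6π closure and tautomerisation build arene ring B as hydroquinone 13; its ortho benzylic/allylic carbinol then loses water to o-quinone methide 14, which closes by oxa-6π electrocyclisation to the pyran ring. The closest known reaction types are the Liebeskind–Moore cyclobutenone ring expansion and the Wulff benzannulation/o-quinone methide/electrocyclisation chromene cascade; no stereocentre is formed.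

**Step 6**
Reactants: 15 8-methoxy-2,2-dimethyl-5-(3-methylbut-2-en-1-yl)-2H-chromen-6-ol
Product: 16 8-methoxy-2,2-dimethyl-5-(3-methylbut-2-en-1-yl)-2H-chromen-6-yl trifluoromethanesulfonate
Conditions: Tf2O, pyridine, CH2Cl2, −20 → 0 °C
Reagents that add atoms: trifluoromethanesulfonic anhydride O=S(=O)(OS(=O)(=O)C(F)(F)F)C(F)(F)F
Why: O-sulfonylation of the only free phenol turns the oxygen left at C6 by the ring expansion into the cross-coupling handle.

**Step 7**
Reactants: 17 4-bromobenzene-1,3-diol (4-bromoresorcinol); 3 1-bromo-3-methylbut-2-ene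
Product: 18 2-bromo-5-[(3-methylbut-2-en-1-yl)oxy]phenol
Conditions: K2CO3 (1.1 equiv), acetone, rt
Reagents that add atoms: none
Why: Williamson etherification; the phenoxide para to bromine is less hindered and more nucleophilic than the one ortho to bromine, so mono-O-prenylation is expected there.

**Step 8**
Reactants: 18 2-bromo-5-[(3-methylbut-2-en-1-yl)oxy]phenol; 19 allylboronic acid pinacol ester
Product: 20 5-[(3-methylbut-2-en-1-yl)oxy]-2-(prop-2-en-1-yl)phenol
Conditions: Pd(dppf)Cl2 (5 mol%), CsF, THF, 70 °C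
Reagents that add atoms: none
Why: Suzuki–Miyaura allylation of the aryl bromide installs the three carbons of the future bridge.

**Step 9**
Reactants: 20 5-[(3-methylbut-2-en-1-yl)oxy]-2-(prop-2-en-1-yl)phenol
Product: 21 tert-butyldimethyl{5-[(3-methylbut-2-en-1-yl)oxy]-2-(prop-2-en-1-yl)phenoxy}silane
Conditions: TBSCl, imidazole, DMF, rt
Reagents that add atoms: tert-butyldimethylsilyl chloride CC(C)(C)[Si](C)(C)Cl
Why: Silyl protection of the phenol; the bulky ortho silyl ether later shields ring-A C3 in the Claisen step.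

**Step 10**
Reactants: 21 tert-butyldimethyl{5-[(3-methylbut-2-en-1-yl)oxy]-2-(prop-2-en-1-yl)phenoxy}silane; 16 chromen-6-yl triflate
Product: 23 tert-butyl{2-[3-(8-methoxy-2,2-dimethyl-5-(3-methylbut-2-en-1-yl)-2H-chromen-6-yl)propyl]-5-[(3-methylbut-2-en-1-yl)oxy]phenoxy}dimethylsilane, via B-alkyl-9-BBN 22 (not isolated)
Conditions: 21, 9-BBN-H, THF, rt; then 16, Pd(dppf)Cl2 (5 mol%), K3PO4 (aq.), THF/DMF, 60 °C
Reagents that add atoms: none
Why: Anti-Markovnikov hydroboration of the terminal alkene by 9-BBN (the trisubstituted prenyl alkenes are untouched), then B-alkyl Suzuki–Miyaura coupling with the aryl triflate, builds the saturated bridge without any hydrogenation.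

**Step 11**
Reactants: 23 coupled diarylpropane
Product: 24 5-[(tert-butyldimethylsilyl)oxy]-4-{3-[8-methoxy-2,2-dimethyl-5-(3-methylbut-2-en-1-yl)-2H-chromen-6-yl]propyl}-2-(2-methylbut-3-en-2-yl)phenol
Conditions: Eu(fod)3 (10 mol%), PhMe, 90 °C
Reagents that add atoms: none
Why: Eu(III)-catalysed aromatic Claisen ([3,3]) rearrangement of the aryl prenyl ether delivers the 1,1-dimethylallyl group to the open ortho carbon C5, since C3 is shielded by the OTBS group and the para position is substituted.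

**Step 12**
Reactants: 24 Claisen product
Product: 25 Kazinol K
Conditions: NaSEt (6 equiv), DMF, 120 °C, Ar; then 1 M HCl, 0 °C
Reagents that add atoms: none
Why: Thiolate SN2 demethylation of the aryl methyl ether and thiolate cleavage of the aryl silyl ether under non-acidic conditions spare the prenyl, 1,1-dimethylallyl and chromene alkenes.

**Compound list**
1 | 3-methylbut-2-enal (prenal) | CC(C)=CC=O | starting material
2 | ethynylmagnesium bromide | C#C[Mg]Br | starting material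
3 | 1-bromo-3-methylbut-2-ene (prenyl bromide) | CC(C)=CCBr | starting material
4 | bromomagnesium 5-methylhex-4-en-1-yn-3-olate (racemic, not isolated) | CC(C)=CC(O[Mg]Br)C#C | intermediate
5 | 2,9-dimethyldeca-2,8-dien-5-yn-4-ol (racemic) | CC(C)=CC(O)C#CCC=C(C)C | intermediate
6 | (5E)-2,9-dimethyl-5-(tributylstannyl)deca-2,5,8-trien-4-ol (racemic) | CC(C)=CC(O)/C(=C\CC=C(C)C)[Sn](CCCC)(CCCC)CCCC | intermediate
7 | 3,4-dimethoxycyclobut-3-ene-1,2-dione (dimethyl squarate) | COC1=C(OC)C(=O)C1=O | starting material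
8 | 4-hydroxy-2,3-dimethoxycyclobut-2-en-1-one (racemic, not isolated) | COC1=C(OC)C(O)C1=O | intermediate
9 | 3-methoxycyclobut-3-ene-1,2-dione (methyl semisquarate) | COC1=CC(=O)C1=O | intermediate
10 | lithium (5Z)-5-lithio-2,9-dimethyldeca-2,5,8-trien-4-olate (Li in place of Sn, geometry retained, not isolated) | CC(C)=CC(O[Li])/C([Li])=C\CC=C(C)C | intermediate
11 | 4-hydroxy-4-[(5E)-4-hydroxy-2,9-dimethyldeca-2,5,8-trien-5-yl]-3-methoxycyclobut-2-en-1-one (diastereomer mixture, racemic) | COC1=CC(=O)C1(O)/C(=C/CC=C(C)C)C(O)C=C(C)C | intermediate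
12 | 4-hydroxy-5-(1-hydroxy-3-methylbut-2-en-1-yl)-3-methoxy-9-methyldeca-1,3,5,8-tetraen-1-one (dienylketene, not isolated) | O=C=C/C(OC)=C(O)\C(=C\CC=C(C)C)C(O)C=C(C)C | intermediate
13 | 2-(1-hydroxy-3-methylbut-2-en-1-yl)-6-methoxy-3-(3-methylbut-2-en-1-yl)benzene-1,4-diol (not isolated) | COc1cc(O)c(CC=C(C)C)c(C(O)C=C(C)C)c1O | intermediate
14 | 4-hydroxy-2-methoxy-5-(3-methylbut-2-en-1-yl)-6-(3-methylbut-2-en-1-ylidene)cyclohexa-2,4-dien-1-one (o-quinone methide, not isolated) | COC1=CC(O)=C(CC=C(C)C)C(=CC=C(C)C)C1=O | intermediate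
15 | 8-methoxy-2,2-dimethyl-5-(3-methylbut-2-en-1-yl)-2H-chromen-6-ol | COc1cc(O)c(CC=C(C)C)c2C=CC(C)(C)Oc12 | intermediate
16 | 8-methoxy-2,2-dimethyl-5-(3-methylbut-2-en-1-yl)-2H-chromen-6-yl trifluoromethanesulfonate | COc1cc(OS(=O)(=O)C(F)(F)F)c(CC=C(C)C)c2C=CC(C)(C)Oc12 | intermediate
17 | 4-bromobenzene-1,3-diol (4-bromoresorcinol) | Oc1ccc(Br)c(O)c1 | starting material
18 | 2-bromo-5-[(3-methylbut-2-en-1-yl)oxy]phenol | Oc1cc(OCC=C(C)C)ccc1Br | intermediate
19 | 4,4,5,5-tetramethyl-2-(prop-2-en-1-yl)-1,3,2-dioxaborolane (allylboronic acid pinacol ester) | C=CCB1OC(C)(C)C(C)(C)O1 | starting material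
20 | 5-[(3-methylbut-2-en-1-yl)oxy]-2-(prop-2-en-1-yl)phenol | C=CCc1ccc(OCC=C(C)C)cc1O | intermediate
21 | tert-butyldimethyl{5-[(3-methylbut-2-en-1-yl)oxy]-2-(prop-2-en-1-yl)phenoxy}silane | C=CCc1ccc(OCC=C(C)C)cc1O[Si](C)(C)C(C)(C)C | intermediate
22 | 9-{3-[2-(tert-butyldimethylsilyloxy)-4-(3-methylbut-2-en-1-yloxy)phenyl]propyl}-9-borabicyclo[3.3.1]nonane (not isolated) | CC(C)=CCOc1ccc(CCCB2C3CCCC2CCC3)c(O[Si](C)(C)C(C)(C)C)c1 | intermediate
23 | tert-butyl{2-[3-(8-methoxy-2,2-dimethyl-5-(3-methylbut-2-en-1-yl)-2H-chromen-6-yl)propyl]-5-[(3-methylbut-2-en-1-yl)oxy]phenoxy}dimethylsilane | COc1cc(CCCc2ccc(OCC=C(C)C)cc2O[Si](C)(C)C(C)(C)C)c(CC=C(C)C)c2C=CC(C)(C)Oc12 | intermediate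
24 | 5-[(tert-butyldimethylsilyl)oxy]-4-{3-[8-methoxy-2,2-dimethyl-5-(3-methylbut-2-en-1-yl)-2H-chromen-6-yl]propyl}-2-(2-methylbut-3-en-2-yl)phenol | COc1cc(CCCc2cc(C(C)(C)C=C)c(O)cc2O[Si](C)(C)C(C)(C)C)c(CC=C(C)C)c2C=CC(C)(C)Oc12 | intermediate
25 | Kazinol K, 4-{3-[8-hydroxy-2,2-dimethyl-5-(3-methylbut-2-en-1-yl)-2H-chromen-6-yl]propyl}-6-(2-methylbut-3-en-2-yl)benzene-1,3-diol (achiral) | C=CC(C)(C)c1cc(CCCc2cc(O)c3c(c2CC=C(C)C)C=CC(C)(C)O3)c(O)cc1O | target

**Total step count:** 12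
**Longest linear sequence:** 8 steps (1 → 2 → 4 → 5 → 6 → 10 → 11 → 12)

**Three steps most likely to fail, each with a fallback**

Step 5 (the ring expansion / o-quinone methide / oxa-6π cascade). The free side-chain carbinol is the weak point, because it can trap the ketene or ionise too early. The fallback sets out from 6 and comes back at 15. TBSCl/imidazole converts 6 into tert-butyl{[(5E)-2,9-dimethyl-5-(tributylstannyl)deca-2,5,8-trien-4-yl]oxy}dimethylsilane F1. The same Sn–Li exchange and addition to 9 give 4-{(5E)-4-[(tert-butyldimethylsilyl)oxy]-2,9-dimethyldeca-2,5,8-trien-5-yl}-4-hydroxy-3-methoxycyclobut-2-en-1-one F2. Heating (PhMe, 110 °C) then gives, by ring expansion only, the isolable arene 2-{1-[(tert-butyldimethylsilyl)oxy]-3-methylbut-2-en-1-yl}-6-methoxy-3-(3-methylbut-2-en-1-yl)benzene-1,4-diol F3. In a separate flask PPTS (cat., PhMe, 60 °C) expels the silanol, and the o-quinone methide closes to 15; the two rings are then made in two operations.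

Step 2 (tin must go to the carbinol-proximal alkyne carbon). The fallback sets out from 5 and comes back at 16 by reversing the regiochemical roles of both partners. Red-Al trans-hydroalumination of 5 and iodinolysis give (5Z)-6-iodo-2,9-dimethyldeca-2,5,8-trien-4-ol F4, with iodine distal to the carbinol (fixed by the five-membered alkoxyaluminate). Its dianion (t-BuLi, 3 equiv, −78 °C) is added to dimethyl squarate 7 and both alkoxides are silylated (TBSOTf) to give 4-[(tert-butyldimethylsilyl)oxy]-4-{(5Z)-4-[(tert-butyldimethylsilyl)oxy]-2,9-dimethyldeca-2,5,8-trien-6-yl}-2,3-dimethoxycyclobut-2-en-1-one F5. LiAlH(Ot-Bu)3 reduction of the remaining carbonyl and acid-induced carbonyl transposition give 4-[(tert-butyldimethylsilyl)oxy]-4-{(5Z)-4-[(tert-butyldimethylsilyl)oxy]-2,9-dimethyldeca-2,5,8-trien-6-yl}-2-methoxycyclobut-2-en-1-one F6. Thermolysis (PhMe, 110 °C) runs the same ring expansion, silanol loss and oxa-6π closure to tert-butyl{[8-methoxy-2,2-dimethyl-5-(3-methylbut-2-en-1-yl)-2H-chromen-6-yl]oxy}dimethylsilane F7, which CsF/PhNTf2 converts directly into 16.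

Step 12 (hot thiolate on the finished, alkene-rich skeleton). The fallback sets out from 15 and comes back at 25 by moving the demethylation to the robust chromenol stage. NaSEt/DMF converts 15 into 2,2-dimethyl-5-(3-methylbut-2-en-1-yl)-2H-chromene-6,8-diol F8. TBSCl/imidazole silylates the less hindered 8-OH (the 6-OH is flanked by the prenyl group) to give 8-[(tert-butyldimethylsilyl)oxy]-2,2-dimethyl-5-(3-methylbut-2-en-1-yl)-2H-chromen-6-ol F9, and Tf2O/pyridine gives 8-[(tert-butyldimethylsilyl)oxy]-2,2-dimethyl-5-(3-methylbut-2-en-1-yl)-2H-chromen-6-yl trifluoromethanesulfonate F10. B-alkyl Suzuki coupling with 22 gives the 8-O-TBS analogue of 23 F11, the Eu(fod)3 Claisen rearrangement gives the 8-O-TBS analogue of 24 F12, and TBAF (THF, 0 °C) removes both silyl groups to give 25.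

**Further compounds**
F1 | step 5 | tert-butyl{[(5E)-2,9-dimethyl-5-(tributylstannyl)deca-2,5,8-trien-4-yl]oxy}dimethylsilane | CC(C)=CC(O[Si](C)(C)C(C)(C)C)/C(=C\CC=C(C)C)[Sn](CCCC)(CCCC)CCCC
F2 | step 5 | 4-{(5E)-4-[(tert-butyldimethylsilyl)oxy]-2,9-dimethyldeca-2,5,8-trien-5-yl}-4-hydroxy-3-methoxycyclobut-2-en-1-one | COC1=CC(=O)C1(O)/C(=C/CC=C(C)C)C(O[Si](C)(C)C(C)(C)C)C=C(C)C
F3 | step 5 | 2-{1-[(tert-butyldimethylsilyl)oxy]-3-methylbut-2-en-1-yl}-6-methoxy-3-(3-methylbut-2-en-1-yl)benzene-1,4-diol | COc1cc(O)c(CC=C(C)C)c(C(O[Si](C)(C)C(C)(C)C)C=C(C)C)c1O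
F4 | step 2 | (5Z)-6-iodo-2,9-dimethyldeca-2,5,8-trien-4-ol | CC(C)=CC(O)/C=C(\I)CC=C(C)C
F5 | step 2 | 4-[(tert-butyldimethylsilyl)oxy]-4-{(5Z)-4-[(tert-butyldimethylsilyl)oxy]-2,9-dimethyldeca-2,5,8-trien-6-yl}-2,3-dimethoxycyclobut-2-en-1-one | COC1=C(OC)C(=O)C1(O[Si](C)(C)C(C)(C)C)/C(CC=C(C)C)=C\C(O[Si](C)(C)C(C)(C)C)C=C(C)C
F6 | step 2 | 4-[(tert-butyldimethylsilyl)oxy]-4-{(5Z)-4-[(tert-butyldimethylsilyl)oxy]-2,9-dimethyldeca-2,5,8-trien-6-yl}-2-methoxycyclobut-2-en-1-one | COC1=CC(O[Si](C)(C)C(C)(C)C)(/C(CC=C(C)C)=C\C(O[Si](C)(C)C(C)(C)C)C=C(C)C)C1=O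
F7 | step 2 | tert-butyl{[8-methoxy-2,2-dimethyl-5-(3-methylbut-2-en-1-yl)-2H-chromen-6-yl]oxy}dimethylsilane | COc1cc(O[Si](C)(C)C(C)(C)C)c(CC=C(C)C)c2C=CC(C)(C)Oc12
F8 | step 12 | 2,2-dimethyl-5-(3-methylbut-2-en-1-yl)-2H-chromene-6,8-diol | Oc1cc(O)c(CC=C(C)C)c2C=CC(C)(C)Oc12
F9 | step 12 | 8-[(tert-butyldimethylsilyl)oxy]-2,2-dimethyl-5-(3-methylbut-2-en-1-yl)-2H-chromen-6-ol | CC(C)(C)[Si](C)(C)Oc1cc(O)c(CC=C(C)C)c2C=CC(C)(C)Oc12
F10 | step 12 | 8-[(tert-butyldimethylsilyl)oxy]-2,2-dimethyl-5-(3-methylbut-2-en-1-yl)-2H-chromen-6-yl trifluoromethanesulfonate | CC(C)(C)[Si](C)(C)Oc1cc(OS(=O)(=O)C(F)(F)F)c(CC=C(C)C)c2C=CC(C)(C)Oc12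
F11 | step 12 | 8-O-TBS analogue of 23 (OSiMe2t-Bu in place of OMe at chromene C8) | CC(C)(C)[Si](C)(C)Oc1cc(CCCc2ccc(OCC=C(C)C)cc2O[Si](C)(C)C(C)(C)C)c(CC=C(C)C)c2C=CC(C)(C)Oc12
F12 | step 12 | 8-O-TBS analogue of 24 (OSiMe2t-Bu in place of OMe at chromene C8) | CC(C)(C)[Si](C)(C)Oc1cc(CCCc2cc(C(C)(C)C=C)c(O)cc2O[Si](C)(C)C(C)(C)C)c(CC=C(C)C)c2C=CC(C)(C)Oc12
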